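The leftover that matters here is incoming ligand that never shows up on the complex.

| flask | starting complex | incoming ligand | protic impurity | remark | time |
|---|---|---|---|---|---|
| grey | 6.7 mM | 10 mM | 3 mM | run made earlier |  |
| green | 15 mM | 10 mM | 3 mM | run made earlier |  |
| red | 10 mM | 5 mM | 3 mM | run made earlier |  |
| flask | 10 mM | 10.0 mM | 3.00 mM |  | 10 d |

- grey (time / d: complex with three exchanged / %, complex with two exchanged / %): 2.50: 4.0, 43.4; 5.00: 4.6, 43.3; 8.00: 4.7, 43.7; 10.0: 3.7, 43.0
- green (time / d: complex with three exchanged / %, complex with two exchanged / %): 1.25: 0.6, 21.0; 4.00: 1.5, 21.3; 6.00: 1.1, 21.4; 10.0: 0.9, 21.2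
- red (time / d: complex with three exchanged / %, complex with two exchanged / %): 0.833: 0.4, 13.0; 1.67: 0.1, 13.4; 4.00: 0, 13.6; 10.0: 0.9, 13.7

(each reading ± 0.3 percentage points)



* equivalents of incoming ligand to starting complex, everything else as given, that leave most complex with three exchanged at 10 d
* the amount of complex with three exchanged then, in percent of the starting complex charged
* the amount of complex with three exchanged with the amounts as given

In grey and green the readings stand flat within their scatter from the first one on. I average them and count 2 ligands on each complex with two exchanged and 3 on each with three exchanged. That gives 6.66 mM of ligand found in grey and 6.83 mM in green. So the loss, 3.25 mM, is the charged ligand the complexes do not show. I take it as unchanged at 10.0 mM of ligand, the charge of both runs, carry it to larger charges as an assumption, and from it reckon the mean exchange number: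

m = (c(incoming ligand) − loss) / c(starting complex)

For this flask m is 0.675, more than green at 0.455 and less than grey at 0.994. I take their complex with three exchanged as my bracket for the answer, from 1.02% to 4.25%. Between those runs the readings grow roughly as m squared, so scaling each end tightens my estimate:

1.96% to 2.25%

A mean of 3 needs 3.33 equiv. There my bound from above is 100%. My bound from below is 36.8%, the peak of a chain of equal steps, in case the next exchange keeps pace.

The forecast says 2%, inside my tightened bracket, and 85% at 3.5 equiv, inside the wide one, adding “this optimum is the least certain number”.

The flask gives 2.38%, just above my tightened bracket, and 55.0% at 3.48 equiv, less than forecast.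

    starting complex + incoming ligand ⇌ leaving ligand + complex with one exchanged (K = 0.700, k = 0.0200 M⁻¹ s⁻¹)
    complex with one exchanged + incoming ligand ⇌ leaving ligand + complex with two exchanged (K = 75.0, k = 0.0200 M⁻¹ s⁻¹)
    complex with two exchanged + incoming ligand ⇌ leaving ligand + complex with three exchanged (K = 2.80, k = 6.60 × 10⁻⁴ M⁻¹ s⁻¹)
    complex with three exchanged + incoming ligand ⇌ leaving ligand + complex with four exchanged (K = 0.220, k = 7.50 × 10⁻⁴ M⁻¹ s⁻¹)
    leaving ligand → by-product carried off (k = 7.60 × 10⁻⁶ s⁻¹)
    protic impurity + incoming ligand → quenched reagent (k = 0.0130 M⁻¹ s⁻¹)

At the end of the flask 0.014% of the incoming ligand remains against 63% of the starting complex, so ligand is the limiting reagent. With the ligand level held instead of falling, complex with three exchanged in the flask goes from 2.38% to 38.2%, the largest single effect of those tried, yet a part, 37% of what is missing. At the best charge m is 3.15, yet 20.6% stands as two exchanged and 24.2% as four. In the neighbouring flask with 2.5 mM of starting complex, m is 2.70, the forms with two, three and four exchanged average 2.56, and complex with three exchanged is 35.8%.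

The readings come from a simulation for substances that don't exist; scatter was added.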